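**Plan**

1. Cuts, last bond first: the exocyclic N1–acyl bond (to (E)-dodec-2-enoyl chloride), the C3–acetyl bond, the C4 ketone (carried as C4=CH2), the ring bond N1–C5, the N–C2 acyl bond (hydroxylamine plus acid), and the C–C bond joining the methylidene carbon to the isopentyl chain (Grignard reagent plus diketene).
2. Enabling feature: in the pyrrolidine-2,4-dione ring, N1–C5 lies γ to the C2 carbonyl, so a nitrenoid nitrogen on the C2 acyl group can reach a C5–H bond. Carrying the C4 ketone as an exocyclic methylidene makes those C–H bonds allylic and hides the ketone until ozonolysis.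
3. Forward: the chain C2–C5 plus isobutyl is assembled in one step, two more steps give the dioxazolone, and the only ring closes by C–H amidation. Ozonolysis, C3-acetylation and N1-acylation follow, with the acid chloride made on a side branch.
4. Stereochemistry: C5 (R) is the only stereocentre and is created from an achiral precursor in the ring closure by the chiral iridium catalyst. The E alkene is bought with the acid.

Key step: step 4

Assumption 1: reutericyclin C is taken as the 5R N-[(E)-dodec-2-enoyl] compound of the given SMILES, with the tricarbonyl unit written as its C4 enol.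
Assumption 2: the sense of induction of the catalyst on 7 cannot be predicted with confidence. The (S,S) ligand is written, and its commercial (R,R) antipode would be used if a first run gave the 5S lactam. TsDPEN is N-(p-toluenesulfonyl)-1,2-diphenylethane-1,2-diamine, bound as its amido–amine N,N-chelate.

**Step 1**
Reactants: 1 1-bromo-3-methylbutane; 2 diketene (4-methylideneoxetan-2-one)
Product: 4 6-methyl-3-methylideneheptanoic acid, via isopentylmagnesium bromide 3 (not isolated)
Conditions: Mg, THF, rt; then slow addition to 2 and NiCl2 (5 mol %), THF, −20 °C → rt; 1 M HCl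
Reagents that add atoms: none
Why: Magnesium insertion gives the Grignard reagent, and nickel-catalysed Kumada-type coupling at the vinylic C–O bond of diketene (ring opening of the enol lactone with the methylidene kept) is a known one-step entry to 3-methylidenealkanoic acids; no stereocentre is formed.

**Step 2**
Reactants: 4 6-methyl-3-methylideneheptanoic acid
Product: 6 N-hydroxy-6-methyl-3-methylideneheptanamide, via acyl imidazolide 5 (not isolated)
Conditions: CDI, THF, rt; then NH2OH·HCl, rt
Reagents that add atoms: hydroxylamine hydrochloride, NO.Cl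
Why: Activation of the acid as its acyl imidazolide followed by N-acylation of hydroxylamine is the standard hydroxamic acid synthesis and is mild enough to keep the β,γ-alkene out of conjugation.

**Step 3**
Reactants: 6 N-hydroxy-6-methyl-3-methylideneheptanamide
Product: 7 3-(5-methyl-2-methylidenehexyl)-1,4,2-dioxazol-5-one
Conditions: CDI, CH2Cl2, rt; 1 M HCl wash
Reagents that add atoms: 1,1'-carbonyldiimidazole, O=C(n1ccnc1)n1ccnc1
Why: Carbonylative cyclisation of a hydroxamic acid with CDI (O-acylation, then ring closure by the amide oxygen with loss of imidazole) is the standard preparation of 3-substituted 1,4,2-dioxazol-5-ones.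

**Step 4**
Reactants: 7 3-(5-methyl-2-methylidenehexyl)-1,4,2-dioxazol-5-one
Product: 8 (R)-5-(2-methylpropyl)-4-methylidenepyrrolidin-2-one
Conditions: Cp*IrCl[(S,S)-TsDPEN] (5 mol %), NaB[3,5-(CF3)2C6H3]4 (5 mol %), CH2Cl2/(CF3)2CHOH, 0 °C → rt
Reagents that add atoms: none
Why: Chloride abstraction opens a site at trivalent iridium, the dioxazolone binds through nitrogen and loses CO2 to an iridium acyl nitrenoid, and this inserts in a concerted singlet manner into one of the two enantiotopic C–H bonds of the γ-methylene; the closest known reaction is the enantioselective γ-lactam synthesis from dioxazolones by intramolecular C(sp3)–H amidation, which has been shown for allylic C–H bonds. The pyrrolidinone ring (N1, C2, C3, C4, C5, methylidene exocyclic) closes by 1,5 C–H insertion through a six-centre N···H···C transition state, forming N1–C5. C5 is set by the chiral diamine chelate, whose NH2 group hydrogen-bonds to the acyl oxygen and so fixes which C5 hydrogen faces the nitrenoid; the ligand antipode is chosen for R. The step needs γ insertion over δ or tertiary ε C–H bonds (ring size plus allylic weakening of C5–H by the C4 methylidene), insertion over alkene attack (aziridination would need a 1-azabicyclo[2.1.0]pentanone and attack at the =CH2 terminus is a 5-endo closure), and insertion over Curtius-type loss to the isocyanate (disfavoured by the electron-rich amido chelate).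

**Step 5**
Reactants: 8 (R)-5-(2-methylpropyl)-4-methylidenepyrrolidin-2-one
Product: 10 (R)-5-(2-methylpropyl)pyrrolidine-2,4-dione, via secondary ozonide 9 (not isolated)
Conditions: O3, CH2Cl2, −78 °C, Sudan Red 7B end-point; then PPh3, −78 → 0 °C; NaHCO3 extraction, acidify
Reagents that add atoms: ozone, [O-][O+]=O
Why: Ozonolysis with reductive work-up cleaves the only C=C bond to the C4 ketone and formaldehyde, as in the known unmasking of β-dicarbonyl compounds from β-methylidene carbonyl precursors; C5 is not touched under cold, neutral conditions.

**Step 6**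
Reactants: 10 (R)-5-(2-methylpropyl)pyrrolidine-2,4-dione
Product: 12 (R)-3-acetyl-4-hydroxy-5-(2-methylpropyl)-1,5-dihydro-2H-pyrrol-2-one, via difluoroboron chelate 11 (not isolated)
Conditions: AcCl, BF3·OEt2, 70 °C; then MeOH, reflux
Reagents that add atoms: acetyl chloride, CC(=O)Cl
Why: Boron trifluoride-mediated C3-acylation of pyrrolidine-2,4-diones with acid chlorides, which passes through the difluoroboron chelate of the 3-acyl product and releases it by methanolysis, is an established route to 3-acyltetramic acids and keeps C5 away from base.

**Step 7**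
Reactants: 13 (E)-dodec-2-enoic acid
Product: 14 (E)-dodec-2-enoyl chloride
Conditions: (COCl)2, DMF (cat.), CH2Cl2, 0 °C → rt
Reagents that add atoms: oxalyl chloride, O=C(Cl)C(=O)Cl
Why: Acid chloride formation with oxalyl chloride under DMF catalysis (Vilsmeier-type activation) is standard and leaves the E-configured conjugated alkene unchanged.

**Step 8**
Reactants: 12 (R)-3-acetyl-4-hydroxy-5-(2-methylpropyl)-1,5-dihydro-2H-pyrrol-2-one; 14 (E)-dodec-2-enoyl chloride
Product: 16 reutericyclin C [(R)-3-acetyl-1-((E)-dodec-2-enoyl)-4-hydroxy-5-(2-methylpropyl)-1,5-dihydro-2H-pyrrol-2-one], via dilithium dianion 15 (not isolated)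
Conditions: n-BuLi (2.1 equiv), THF, −78 °C; then 14, −78 → −20 °C; 1 M HCl
Reagents that add atoms: none
Why: Double deprotonation gives the O,N-dianion, whose amide nitrogen is the more reactive site, so the acid chloride acylates N1 by nucleophilic acyl substitution (imide formation) as in known N-acylations of 3-acetyltetramic acids, while the enolate character of C3–C4–O keeps C5–H from being removed and C5 stays R.

**Compound list**

1 | 1-bromo-3-methylbutane | CC(C)CCBr | starting material
2 | diketene (4-methylideneoxetan-2-one) | C=C1CC(=O)O1 | starting material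
3 | isopentylmagnesium bromide [(3-methylbutyl)magnesium bromide] | CC(C)CC[Mg]Br | intermediate
4 | 6-methyl-3-methylideneheptanoic acid | CC(C)CCC(=C)CC(=O)O | intermediate
5 | 1-(imidazol-1-yl)-6-methyl-3-methylideneheptan-1-one (acyl imidazolide) | CC(C)CCC(=C)CC(=O)n1ccnc1 | intermediate
6 | N-hydroxy-6-methyl-3-methylideneheptanamide | CC(C)CCC(=C)CC(=O)NO | intermediate
7 | 3-(5-methyl-2-methylidenehexyl)-1,4,2-dioxazol-5-one | CC(C)CCC(=C)CC1=NOC(=O)O1 | intermediate
8 | (R)-5-(2-methylpropyl)-4-methylidenepyrrolidin-2-one | C=C1CC(=O)N[C@@H]1CC(C)C | intermediate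
9 | (6R)-6-(2-methylpropyl)-1,2,4-trioxa-7-azaspiro[4.4]nonan-8-one (secondary ozonide of 8, both epimers at the spiro carbon) | CC(C)C[C@H]1NC(=O)CC12OCOO2 | intermediate
10 | (R)-5-(2-methylpropyl)pyrrolidine-2,4-dione | O=C1CC(=O)[C@@H](CC(C)C)N1 | intermediate
11 | (5R)-3-[1-(difluoroboranyloxy)ethylidene]-5-(2-methylpropyl)pyrrolidine-2,4-dione (difluoroboron chelate, the C4 oxygen coordinated to boron) | CC(OB(F)F)=C1C(=O)N[C@H](CC(C)C)C1=O | intermediate
12 | (R)-3-acetyl-4-hydroxy-5-(2-methylpropyl)-1,5-dihydro-2H-pyrrol-2-one | CC(=O)C1=C(O)[C@@H](CC(C)C)NC1=O | intermediate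
13 | (E)-dodec-2-enoic acid | CCCCCCCCC/C=C/C(=O)O | starting material
14 | (E)-dodec-2-enoyl chloride | CCCCCCCCC/C=C/C(=O)Cl | intermediate
15 | dilithium salt of 12 (C4 enolate oxygen and N1 deprotonated) | CC(=O)C1=C([O-])[C@@H](CC(C)C)[N-]C1=O.[Li+].[Li+] | intermediate
16 | reutericyclin C, (R)-3-acetyl-1-[(E)-dodec-2-enoyl]-4-hydroxy-5-(2-methylpropyl)-1,5-dihydro-2H-pyrrol-2-one | CCCCCCCCC/C=C/C(=O)N1C(=O)C(C(C)=O)=C(O)[C@H]1CC(C)C | target

**Step count and risks**

Total: 8 steps. Longest linear sequence: 7 steps (steps 1–6 and 8); step 7 is a one-step side branch.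

Most likely to fail, in this order:

Step 4. The nitrenoid may be diverted. The alkene here is 1,1-disubstituted and lies inside the tether, which has not been tried in this amidation. Electrophilic attack at its CH2 terminus, followed by proton loss, would give achiral alkylidene or endocyclic isomers. Curtius-type rearrangement to the allylic isocyanate may compete. The two C5 hydrogens may also be poorly distinguished, because the group the ligand must read at C5 is a plain alkyl chain. The fallback gives up the C–H amidation and takes C5 from the chiral pool. It sets out from diketene 2, which should acetoacetylate methyl D-leucinate hydrochloride (Et3N, CH2Cl2, 0 °C) to methyl N-(3-oxobutanoyl)-D-leucinate F1. A Lacey–Dieckmann cyclisation of this (KOtBu, t-BuOH, rt, short reaction time to limit C5 epimerisation, then acid) closes C3–C4 and comes back to the route at 12, ready for step 8.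

Step 5. Excess ozone may over-oxidise the enol tautomer of the product. The liberated formaldehyde may condense at the unsubstituted C3 to give methylene-bridged dimers. The polar, acidic product may also be lost on work-up. The fallback is a two-stage cleavage without ozone. It sets out from 8, which should be dihydroxylated under Upjohn conditions (K2OsO4·2H2O cat., N-methylmorpholine N-oxide, acetone/H2O) to (5R)-4-hydroxy-4-(hydroxymethyl)-5-(2-methylpropyl)pyrrolidin-2-one F2; both C4 epimers serve. Glycol cleavage with NaIO4 on wet silica gel in CH2Cl2 at 0 °C, where the formaldehyde stays on the support as its hydrate, comes back to the route at 10.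

Step 8. The dianion may be acylated at oxygen as well as nitrogen, may add in conjugate fashion to the enoyl chloride, and the base may epimerise C5. The fallback changes the order of events so that nitrogen is acylated while it is the only acidic site. It sets out from 8, which after deprotonation (LiHMDS, THF, −78 °C) should react with 14 to give (R)-1-[(E)-dodec-2-enoyl]-5-(2-methylpropyl)-4-methylidenepyrrolidin-2-one F3. Ozone to the Sudan Red 7B end-point (CH2Cl2, −78 °C) should attack only the electron-rich 1,1-disubstituted alkene and not the electron-poor enoyl alkene, giving the secondary ozonide F4. PPh3 should reduce this to (R)-1-[(E)-dodec-2-enoyl]-5-(2-methylpropyl)pyrrolidine-2,4-dione F5. O-Acetylation (AcOH, DCC, DMAP, CH2Cl2) to (R)-1-[(E)-dodec-2-enoyl]-2-(2-methylpropyl)-5-oxo-2,5-dihydro-1H-pyrrol-3-yl acetate F6, followed in the same flask by DMAP-mediated O-to-C acyl migration, comes back to the route at the target 16.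

**Further compounds**

F1 | step 4 | methyl N-(3-oxobutanoyl)-D-leucinate | CC(=O)CC(=O)N[C@H](CC(C)C)C(=O)OC
F2 | step 5 | (5R)-4-hydroxy-4-(hydroxymethyl)-5-(2-methylpropyl)pyrrolidin-2-one | CC(C)C[C@H]1NC(=O)CC1(O)CO
F3 | step 8 | (R)-1-[(E)-dodec-2-enoyl]-5-(2-methylpropyl)-4-methylidenepyrrolidin-2-one | CCCCCCCCC/C=C/C(=O)N1C(=O)CC(=C)[C@H]1CC(C)C
F4 | step 8 | (6R)-7-[(E)-dodec-2-enoyl]-6-(2-methylpropyl)-1,2,4-trioxa-7-azaspiro[4.4]nonan-8-one (secondary ozonide of F3) | CCCCCCCCC/C=C/C(=O)N1C(=O)CC2(OCOO2)[C@H]1CC(C)C
F5 | step 8 | (R)-1-[(E)-dodec-2-enoyl]-5-(2-methylpropyl)pyrrolidine-2,4-dione | CCCCCCCCC/C=C/C(=O)N1C(=O)CC(=O)[C@H]1CC(C)C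
F6 | step 8 | (R)-1-[(E)-dodec-2-enoyl]-2-(2-methylpropyl)-5-oxo-2,5-dihydro-1H-pyrrol-3-yl acetate | CCCCCCCCC/C=C/C(=O)N1C(=O)C=C(OC(C)=O)[C@H]1CC(C)C
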